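**Plan**

- Retrosynthesis: the angelate C–O bond and the epoxide C–O bonds are cut first (both are installed late under hydroxyl direction). The C1–C5 bond is cut next: the β-hydroxy ketone triad C4(OH)–C5(H)–C6(=O) on the ring fusion of the trans-hydroazulene is the retron of a semipinacol 1,2-shift, so C1 is put back on C6 to give a cis-decalin 4,5,6-triol 5-mesylate.
- The decalin is cut at C8=C9 (ring-closing metathesis), C6–C7 (methallyl Grignard) and C1–C10 (aldol with acrolein). What remains is the ring C1–C2–C3–C4–C5–C6 with 1-methyl and 4-isopropyl, the p-menthane ring of (R)-carvone; its six carbons become the cyclopentane plus C6 of the target.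
- Forward: the carvone ring comes first, then the cyclohexene C1–C6–C7–C8–C9–C10 by metathesis. One 1,2-shift then inserts C5 into that six-membered ring to make the seven-membered ring, while the carvone ring contracts to the cyclopentane. C6 reduction, angelate and epoxide follow.
- Stereochemistry: carvone C4 controls C1 (axial aldol) and, through the Zimmerman–Traxler chair, C10. C4 is then erased (Saegusa–Ito) and re-set together with C5 by a 6-OH-directed cis-dihydroxylation. C6 of the decalin comes from chelation control; the shift inverts C5 and retains C1 (trans fusion); the C6 carbinol comes from 4-OH-directed reduction and the epoxide from 10-OH-directed epoxidation.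

Key step: step 10

Numbering: from compound 5 on, all atoms carry the daucane numbers of the target (C1 quaternary methyl carbon, C4 isopropyl carbinol, C5 ring-fusion CH, C6 angelate carbon, C8 methyl-bearing epoxide carbon, C10 secondary carbinol); β is the face of the C1 methyl. Compounds 11–15 are cis-decalins fused at C1–C6 (ring A = C1–C6, ring B = C1, C6–C10).

Assumption: acrolein is taken to add to enolate 4 on the face cis to the C4 isopropyl group (stereoelectronically preferred axial attack on the half-chair, as in the Robinson annulation of dihydrocarvone); this fixes (R)-carvone as the starting enantiomer.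

**Step 1**
Reactants: 1 (R)-(−)-carvone
Product: 2 (R)-carvotanacetone
Conditions: H2 (1 atm), (Ph3P)3RhCl (cat.), benzene, rt
Reagents that add atoms: none
Why: Homogeneous hydrogenation with Wilkinson's catalyst should reduce the 1,1-disubstituted isopropenyl alkene and leave the trisubstituted enone alkene and C4 untouched.

**Step 2**
Reactants: 2 (R)-carvotanacetone; 3 acrolein
Product: 5 (2R,5R)-2-[(1R)-1-hydroxyprop-2-en-1-yl]-2-methyl-5-(propan-2-yl)cyclohexan-1-one, via lithium enolate 4 (not isolated)
Conditions: L-Selectride (1.05 equiv), THF, −78 °C; then acrolein, −78 °C; AcOH quench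
Reagents that add atoms: acrolein, C=CC=O
Why: Reductive aldol reaction: 1,4-reduction gives the tetrasubstituted enolate regiospecifically, acrolein should add 1,2 by axial attack cis to the equatorial C4 isopropyl (sets C1), and a chair Zimmerman–Traxler transition state with the vinyl group equatorial on the E-type ring enolate should set C10 (OH anti to the ring CH2).

**Step 3**
Reactants: 5 aldol product
Product: 6 bis-TMS derivative of 5 (10-O-TMS ether and C5=C6 trimethylsilyl enol ether)
Conditions: TMSOTf (2.5 equiv), Et3N, CH2Cl2, 0 °C to rt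
Reagents that add atoms: trimethylsilyl triflate, C[Si](C)(C)OS(=O)(=O)C(F)(F)F
Why: Soft enolization silylates the carbinol and gives the only possible silyl enol ether, toward C5, because C1 is quaternary.

**Step 4**
Reactants: 6 bis-TMS derivative
Product: 8 (6R)-6-[(1R)-1-hydroxyprop-2-en-1-yl]-6-methyl-3-(propan-2-yl)cyclohex-2-en-1-one, via enone TMS ether 7 (not isolated)
Conditions: Pd(OAc)2 (1.05 equiv), MeCN, rt; then 1 M HCl, THF, 0 °C
Reagents that add atoms: none
Why: Saegusa–Ito oxidation (Pd enolate at C5, β-hydride elimination of H4) should give the 4,5-enone and erase the C4 relay stereocentre, after which dilute acid cleaves the secondary TMS ether.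

**Step 5**
Reactants: 8 hydroxy enone; 9 (2-methylprop-2-en-1-yl)magnesium chloride
Product: 10 (1S,6R)-6-[(1R)-1-hydroxyprop-2-en-1-yl]-6-methyl-1-(2-methylprop-2-en-1-yl)-3-(propan-2-yl)cyclohex-2-en-1-ol
Conditions: methallylmagnesium chloride (3 equiv), THF, −78 °C; aq. NH4Cl
Reagents that add atoms: (2-methylprop-2-en-1-yl)magnesium chloride, CC(=C)C[Mg]Cl
Why: Chelation-controlled 1,2-addition of an allylic Grignard reagent: the magnesium alkoxide of O10 chelates the C6 carbonyl, which holds C10 in the carbonyl plane and the C1 methyl pseudoaxial, so the nucleophile should enter anti to the methyl and give the 6β-alcohol with C7 cis to C10.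

**Step 6**
Reactants: 10 diene diol
Product: 11 cis-decalin diene diol (1β-CH3, 6β-OH, 10α-OH, 4-iPr, 8-CH3, C4=C5, C8=C9)
Conditions: Grubbs II (5 mol%), CH2Cl2, 40 °C
Reagents that add atoms: none
Why: Ring-closing metathesis of the cis-disposed vinyl and methallyl groups should close ring B as a cyclohexene with the trisubstituted C8=C9 alkene, with loss of ethene.

**Step 7**
Reactants: 11 cis-decalin diene diol
Product: 12 10-O-TBS ether of 11
Conditions: TBSOTf (1.1 equiv), 2,6-lutidine, CH2Cl2, −78 °C
Reagents that add atoms: tert-butyldimethylsilyl triflate, CC(C)(C)[Si](C)(C)OS(=O)(=O)C(F)(F)F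
Why: Silylation at low temperature should discriminate the secondary allylic 10-OH from the tertiary ring-fusion 6-OH, which is needed free in step 8.

**Step 8**
Reactants: 12 TBS ether
Product: 14 4β,5β,6β-triol (10α-OTBS, C8=C9), via osmate ester 13 (not isolated)
Conditions: OsO4 (1.05 equiv), TMEDA, CH2Cl2, −78 °C; then aq. Na2SO3, THF, 60 °C
Reagents that add atoms: osmium tetroxide, O=[Os](=O)(=O)=O
Why: Hydrogen-bond-directed dihydroxylation with OsO4·TMEDA: the free allylic 6-OH should deliver the reagent to the β face of C4=C5 only (the other alkene has a silylated allylic oxygen), setting C4 and C5 as the all-cis triol.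

**Step 9**
Reactants: 14 triol
Product: 15 5β-mesylate of 14
Conditions: MsCl (1.2 equiv), pyridine, CH2Cl2, 0 °C
Reagents that add atoms: methanesulfonyl chloride, CS(=O)(=O)Cl
Why: Only the secondary equatorial 5-OH should be sulfonylated, since both flanking hydroxyls are tertiary.

**Step 10**
Reactants: 15 mesylate
Product: 16 10α-(tert-butyldimethylsilyloxy)-4β-hydroxy-trans-dauc-8-en-6-one (1β-CH3, 5α-H)
Conditions: Et3Al (3.5 equiv), CH2Cl2, −78 to −20 °C; aq. Rochelle salt
Reagents that add atoms: none
Why: Et3Al turns both tertiary hydroxyls into aluminium alkoxides and activates the mesylate; in the only low-energy chair of ring A (4-iPr, 5-OMs and 1-CH3 equatorial; 4-OH, 6-OH and C10 axial) the C6–C1 ring bond is antiperiplanar to C5–OMs, so C1 shifts from C6 to C5 as mesylate leaves and O6 becomes the C6 carbonyl, a semipinacol (pinacol-type) rearrangement of a 2-hydroxy sulfonate, the reaction type long used to turn cis-decalin-diol monosulfonates into hydroazulenones. No ring is closed by cyclization: the one 1,2-alkyl shift contracts the cyclohexane C1–C2–C3–C4–C5–C6 to the cyclopentane C1–C2–C3–C4–C5 and expands the cyclohexene C1–C6–C7–C8–C9–C10 to the cycloheptenone by inserting C5 between C1 and C6. The shift is suprafacial and stereospecific: C1 migrates with retention and C5 is inverted, so H5 stays α and the new C1–C5 bond makes the trans ring fusion, while the untouched 4β-OH ends cis to C6. The selectivity needed is migration of C1 and not of C3 (also antiperiplanar and pushed by O4), of C7, or closure to an epoxide; it should be secured by the much higher migratory aptitude of the fully substituted C1 over the CH2 carbon C3, by the gauche placement of C7, and by the gauche relation of both hydroxyls to the mesylate. The non-basic aluminium medium should keep the β-hydroxy ketone from retro-aldol cleavage, C5 from epimerizing and the β,γ-alkene from moving into conjugation.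

**Step 11**
Reactants: 16 hydroxy ketone
Product: 17 10α-(tert-butyldimethylsilyloxy)-trans-dauc-8-ene-4β,6α-diol
Conditions: Me4NBH(OAc)3, MeCN/AcOH, −30 °C
Reagents that add atoms: none
Why: Evans–Saksena reduction: the 4β-alkoxy(diacetoxy)borohydride should deliver hydride intramolecularly to the β face of the C6 ketone and give the 6α-alcohol (1,3-anti to the 4-OH).

**Step 12**
Reactants: 17 diol; 18 angelic acid
Product: 20 6α-angelate of 17, via mixed anhydride 19 (not isolated)
Conditions: angelic acid, 2,4,6-trichlorobenzoyl chloride, Et3N, toluene, rt; then 17, 75 °C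
Reagents that add atoms: angelic acid, C/C=C(/C)C(=O)O
Why: Yamaguchi esterification through the mixed anhydride should acylate the only free secondary hydroxyl, and leaving out DMAP should keep the Z (angelate) geometry.

**Step 13**
Reactants: 20 silyl ether angelate
Product: 21 6α-angeloyloxy-trans-dauc-8-ene-4β,10α-diol
Conditions: HF·pyridine, THF/pyridine, 0 °C to rt
Reagents that add atoms: none
Why: Fluoride-mediated desilylation should cleave the secondary allylic TBS ether without touching the ester, the tertiary alcohol or the alkene.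

**Step 14**
Reactants: 21 allylic alcohol
Product: 22 6α-angeloyloxy-8α,9α-epoxy-trans-daucane-4β,10α-diol
Conditions: VO(acac)2 (5 mol%), t-BuOOH, CH2Cl2, 0 °C to rt
Reagents that add atoms: tert-butyl hydroperoxide, CC(C)(C)OO
Why: Vanadium-catalysed hydroxyl-directed epoxidation: the 10α-OH should deliver oxygen to the α face of the allylic C8=C9 alkene (syn epoxy alcohol), while the electron-poor angelate alkene is inert.

**Compound list**

1 | (R)-(−)-carvone, (5R)-2-methyl-5-(prop-1-en-2-yl)cyclohex-2-en-1-one | CC1=CC[C@@H](C(C)=C)CC1=O | starting material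
2 | (R)-carvotanacetone, (5R)-2-methyl-5-(propan-2-yl)cyclohex-2-en-1-one | CC1=CC[C@@H](C(C)C)CC1=O | intermediate
3 | acrolein | C=CC=O | starting material
4 | lithium (5R)-2-methyl-5-(propan-2-yl)cyclohex-1-en-1-olate | CC1=C([O-])C[C@H](C(C)C)CC1.[Li+] | intermediate (not isolated)
5 | (2R,5R)-2-[(1R)-1-hydroxyprop-2-en-1-yl]-2-methyl-5-(propan-2-yl)cyclohexan-1-one | C=C[C@@H](O)[C@@]1(C)CC[C@@H](C(C)C)CC1=O | intermediate
6 | bis-TMS derivative of 5 (10-O-TMS ether, C5=C6 trimethylsilyl enol ether) | C=C[C@@H](O[Si](C)(C)C)[C@@]1(C)CC[C@@H](C(C)C)C=C1O[Si](C)(C)C | intermediate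
7 | (6R)-6-methyl-3-(propan-2-yl)-6-[(1R)-1-(trimethylsilyloxy)prop-2-en-1-yl]cyclohex-2-en-1-one | C=C[C@@H](O[Si](C)(C)C)[C@@]1(C)CCC(C(C)C)=CC1=O | intermediate (not isolated)
8 | (6R)-6-[(1R)-1-hydroxyprop-2-en-1-yl]-6-methyl-3-(propan-2-yl)cyclohex-2-en-1-one | C=C[C@@H](O)[C@@]1(C)CCC(C(C)C)=CC1=O | intermediate
9 | (2-methylprop-2-en-1-yl)magnesium chloride | CC(=C)C[Mg]Cl | starting material
10 | (1S,6R)-6-[(1R)-1-hydroxyprop-2-en-1-yl]-6-methyl-1-(2-methylprop-2-en-1-yl)-3-(propan-2-yl)cyclohex-2-en-1-ol | C=C[C@@H](O)[C@@]1(C)CCC(C(C)C)=C[C@@]1(O)CC(C)=C | intermediate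
11 | cis-decalin diene diol (fusion C1–C6; 1β-CH3, 6β-OH, 10α-OH, 4-iPr, 8-CH3, C4=C5, C8=C9) | CC1=C[C@@H](O)[C@@]2(C)CCC(C(C)C)=C[C@@]2(O)C1 | intermediate
12 | 10-O-TBS ether of 11 | CC1=C[C@@H](O[Si](C)(C)C(C)(C)C)[C@@]2(C)CCC(C(C)C)=C[C@@]2(O)C1 | intermediate
13 | osmate(VI) ester of 12 (OsO2·TMEDA bound to the 4β and 5β oxygens, 6β-OH free) | CC1=C[C@@H](O[Si](C)(C)C(C)(C)C)[C@@]2(C)CC[C@]3(C(C)C)O[Os-2]4(=O)(=O)([N+](C)(C)CC[N+]4(C)C)O[C@@H]3[C@@]2(O)C1 | intermediate (not isolated)
14 | cis-decalin 4β,5β,6β-triol (10α-OTBS, C8=C9) | CC1=C[C@@H](O[Si](C)(C)C(C)(C)C)[C@@]2(C)CC[C@@](O)(C(C)C)[C@H](O)[C@@]2(O)C1 | intermediate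
15 | 5β-mesylate of 14 | CC1=C[C@@H](O[Si](C)(C)C(C)(C)C)[C@@]2(C)CC[C@@](O)(C(C)C)[C@H](OS(C)(=O)=O)[C@@]2(O)C1 | intermediate
16 | 10α-(tert-butyldimethylsilyloxy)-4β-hydroxy-trans-dauc-8-en-6-one | O=C1CC(C)=C[C@@H](O[Si](C)(C)C(C)(C)C)[C@@]2(C)CC[C@@](O)(C(C)C)[C@H]12 | intermediate
17 | 10α-(tert-butyldimethylsilyloxy)-trans-dauc-8-ene-4β,6α-diol | O[C@H]1CC(C)=C[C@@H](O[Si](C)(C)C(C)(C)C)[C@@]2(C)CC[C@@](O)(C(C)C)[C@H]12 | intermediate
18 | angelic acid, (Z)-2-methylbut-2-enoic acid | C/C=C(/C)C(=O)O | starting material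
19 | (Z)-2-methylbut-2-enoic 2,4,6-trichlorobenzoic anhydride | C/C=C(/C)C(=O)OC(=O)c1c(Cl)cc(Cl)cc1Cl | intermediate (not isolated)
20 | 6α-angeloyloxy-10α-(tert-butyldimethylsilyloxy)-trans-dauc-8-en-4β-ol | C/C=C(/C)C(=O)O[C@H]1CC(C)=C[C@@H](O[Si](C)(C)C(C)(C)C)[C@@]2(C)CC[C@@](O)(C(C)C)[C@H]12 | intermediate
21 | 6α-angeloyloxy-trans-dauc-8-ene-4β,10α-diol | C/C=C(/C)C(=O)O[C@H]1CC(C)=C[C@@H](O)[C@@]2(C)CC[C@@](O)(C(C)C)[C@H]12 | intermediate
22 | 6α-angeloyloxy-8α,9α-epoxy-trans-daucane-4β,10α-diol | C/C=C(/C)C(=O)O[C@H]1C[C@@]2(C)O[C@H]2[C@@H](O)[C@@]2(C)CC[C@@](O)(C(C)C)[C@H]12 | target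

**Summary**

Total step count: 14. Longest linear sequence: 14 steps, from (R)-carvone 1.

**Steps most likely to fail**

Step 10 (key step). The risk is a competing 1,2-shift of C3, which is also antiperiplanar to the mesylate and is pushed by the free C4 alkoxide; this contracts ring A to an acylcyclopentane without expanding ring B. No simple protecting-group scheme distinguishes the two tertiary hydroxyls once both are free, so the fallback unmasks O6 last and leaves it as the only oxygen able to push. It sets out from 12 and comes back at 16. The osmate ester 13 is treated, before cleavage, with N-(trimethylsilyl)imidazole to give the 6-O-TMS osmate ester F1. Ethylenediamine in CH2Cl2 then frees the 4β,5β-diol 6-O-TMS ether F2. MsCl/pyridine gives the 5-mesylate F3 and TESOTf/2,6-lutidine the 4-O-TES ether F4. K2CO3/MeOH at 0 °C should remove only the TMS group to give the 6-hydroxy mesylate F5. Et3Al as in step 10 then gives the 4-O-TES ketone F6, and buffered HF·pyridine (tertiary TES before secondary TBS) gives 16.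

Step 2. The risk is poor facial selectivity at C1 under the remote 1,4-control of C4; after step 4 has erased C4 this shows up as low enantiomeric purity of 8. The fallback sets out from 5 (as the C1-epimer mixture, carried unchanged through steps 3 and 4) and comes back at 8. Scalemic 8 is submitted to a Sharpless kinetic resolution of the secondary allylic alcohol (Ti(OiPr)4, D-(−)-DIPT, t-BuOOH, 4 Å sieves, CH2Cl2, −20 °C). The unwanted enantiomer should react fast and be removed as the erythro epoxy alcohol of ent-8 F7, while enantioenriched 8 is recovered and goes on to step 5.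

Step 8. The risk is osmylation of the C8=C9 alkene (homoallylic to the 6-OH) in competition with the hindered C4=C5 alkene. The fallback sets out from 11 and comes back at 15. MnO2 should oxidize only the secondary allylic 10-OH to the 10-ketone F8, whose C8=C9 alkene is then part of an enone and inert to OsO4. OsO4/TMEDA followed by Na2SO3 gives the triol enone F9, and MsCl/pyridine the mesylate enone F10. Me4NBH(OAc)3 (hydride delivered from O6, 1,3-anti) should give the 10α-alcohol F11, and TBSOTf/2,6-lutidine at −78 °C gives 15.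

**Further compounds**

F1 | step 10 | 6-O-TMS osmate(VI) ester (TMEDA complex) of 12 | CC1=C[C@@H](O[Si](C)(C)C(C)(C)C)[C@@]2(C)CC[C@]3(C(C)C)O[Os-2]4(=O)(=O)([N+](C)(C)CC[N+]4(C)C)O[C@@H]3[C@@]2(O[Si](C)(C)C)C1
F2 | step 10 | 4β,5β-diol 6-O-TMS ether (10α-OTBS) | CC1=C[C@@H](O[Si](C)(C)C(C)(C)C)[C@@]2(C)CC[C@@](O)(C(C)C)[C@H](O)[C@@]2(O[Si](C)(C)C)C1
F3 | step 10 | 5β-mesylate of F2 | CC1=C[C@@H](O[Si](C)(C)C(C)(C)C)[C@@]2(C)CC[C@@](O)(C(C)C)[C@H](OS(C)(=O)=O)[C@@]2(O[Si](C)(C)C)C1
F4 | step 10 | 4-O-TES ether of F3 | CC1=C[C@@H](O[Si](C)(C)C(C)(C)C)[C@@]2(C)CC[C@@](O[Si](CC)(CC)CC)(C(C)C)[C@H](OS(C)(=O)=O)[C@@]2(O[Si](C)(C)C)C1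
F5 | step 10 | 6β-hydroxy 5β-mesylate 4-O-TES ether | CC1=C[C@@H](O[Si](C)(C)C(C)(C)C)[C@@]2(C)CC[C@@](O[Si](CC)(CC)CC)(C(C)C)[C@H](OS(C)(=O)=O)[C@@]2(O)C1
F6 | step 10 | 4-O-TES ether of 16 | O=C1CC(C)=C[C@@H](O[Si](C)(C)C(C)(C)C)[C@@]2(C)CC[C@@](O[Si](CC)(CC)CC)(C(C)C)[C@H]12
F7 | step 2 | erythro epoxy alcohol of ent-8 | O[C@H]([C@]1(C)CCC(C(C)C)=CC1=O)[C@@H]1CO1
F8 | step 8 | 10-ketone of 11 (6β-hydroxy dienone) | CC1=CC(=O)[C@@]2(C)CCC(C(C)C)=C[C@@]2(O)C1
F9 | step 8 | 4β,5β,6β-trihydroxy 10-ketone | CC1=CC(=O)[C@@]2(C)CC[C@@](O)(C(C)C)[C@H](O)[C@@]2(O)C1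
F10 | step 8 | 5β-mesylate of F9 | CC1=CC(=O)[C@@]2(C)CC[C@@](O)(C(C)C)[C@H](OS(C)(=O)=O)[C@@]2(O)C1
F11 | step 8 | 10α-alcohol from F10 (15 without the TBS group) | CC1=C[C@@H](O)[C@@]2(C)CC[C@@](O)(C(C)C)[C@H](OS(C)(=O)=O)[C@@]2(O)C1
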